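The route rests on disconnecting ring C at the C4–C4a bond. The precursor is a 2-(benzyloxy)-3-aryloxy-3-arylacrylic acid whose aryloxy group is a symmetrical 3,5-bis(benzyloxy)phenoxy unit (future ring A) held cis to the carboxyl group. Mixed-anhydride activation makes the acyl carbon attack ring A and, in one operation, forms C4–C4a and closes the pyranone, delivering the fully oxygenated flavonol skeleton. The step exploits ring A: its two carbons ortho to O1 (future C4a and C8) are equivalent and activated by three oxygen donors, so only one ring closure is possible. Orthogonal O-protection then lets O3 and O7 be sulfated while the chelated 5-OH and a masked O3' stay untouched.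

Key step: step 7

Remark: the enol oxygen and ring A carry benzyl groups, so no allyl vinyl ether (open to Claisen or Wittig shifts) is ever present and both partners can be bought; the one allyl ether sits on ring B and is exchanged for a pivalate before hydrogenolysis, which would otherwise saturate it.

Remark: 8 is expected as an E/Z mixture; 10 and 11 are named and drawn as the E isomers (carboxyl cis to the aryloxy group) that ring closure needs, and the Z isomers are carried along because step 7 should interconvert them.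

Remark: the sulfate half-esters are drawn as free hydrogen sulfates, as in the target; the compound would be purified and kept as its disodium salt and the free acid released only at the end by a cold pass through a sulfonic acid resin.

Step 1
Reactants: 1 isovanillin (3-hydroxy-4-methoxybenzaldehyde); 2 allyl bromide
Product: 3 3-(allyloxy)-4-methoxybenzaldehyde
Conditions: K2CO3, DMF, rt
Reagents that add atoms: none
Why: Williamson etherification: the phenoxide formed by K2CO3 displaces bromide from the allylic halide (SN2) and the aldehyde is inert under these conditions.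

Step 2
Reactants: 4 ethyl 2-(benzyloxy)acetate; 3 3-(allyloxy)-4-methoxybenzaldehyde
Product: 6 ethyl 3-[3-(allyloxy)-4-methoxyphenyl]-2-(benzyloxy)-3-hydroxypropanoate (racemic syn/anti mixture), via lithium ester enolate 5 (not isolated)
Conditions: LiN(i-Pr)2, THF, −78 °C; then 3; aq. NH4Cl
Reagents that add atoms: none
Why: Aldol addition of the preformed lithium ester enolate to a non-enolisable aryl aldehyde at low temperature; the two new stereocenters are formed without control (racemic syn/anti mixture) because both are erased in steps 3 and 4.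

Step 3
Reactants: 6 ethyl 3-[3-(allyloxy)-4-methoxyphenyl]-2-(benzyloxy)-3-hydroxypropanoate
Product: 7 ethyl 3-[3-(allyloxy)-4-methoxyphenyl]-2-(benzyloxy)-3-oxopropanoate (racemic)
Conditions: Dess–Martin periodinane, CH2Cl2, rt
Reagents that add atoms: none
Why: Dess–Martin oxidation turns the benzylic secondary alcohol into the ketone under near-neutral conditions that spare the allyl ether, the benzyl ether and the ester; the remaining C2 stereocenter is racemic and is lost in step 4.

Step 4
Reactants: 7 ethyl 3-[3-(allyloxy)-4-methoxyphenyl]-2-(benzyloxy)-3-oxopropanoate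
Product: 8 ethyl 3-[3-(allyloxy)-4-methoxyphenyl]-2-(benzyloxy)-3-chloroprop-2-enoate (E/Z mixture)
Conditions: POCl3, i-Pr2NEt, toluene, 80 °C
Reagents that add atoms: phosphoryl chloride, O=P(Cl)(Cl)Cl
Why: Deoxychlorination of a β-keto ester: the enol is O-phosphorylated by POCl3 and chloride then replaces the phosphate by addition–elimination at the β-carbon, giving the β-chloroacrylate whose alkene geometry need not be controlled.

Step 5
Reactants: 8 ethyl 3-[3-(allyloxy)-4-methoxyphenyl]-2-(benzyloxy)-3-chloroprop-2-enoate; 9 3,5-bis(benzyloxy)phenol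
Product: 10 ethyl (E)-3-[3-(allyloxy)-4-methoxyphenyl]-2-(benzyloxy)-3-[3,5-bis(benzyloxy)phenoxy]prop-2-enoate
Conditions: Cs2CO3, DMF, 80 °C
Reagents that add atoms: none
Why: Nucleophilic vinylic substitution by addition–elimination: the cesium phenoxide adds through oxygen to the β-carbon of the chloroacrylate and chloride leaves from the ester enolate, the polar aprotic medium favouring O- over C-attack of the phenoxide.

Step 6
Reactants: 10 ethyl (E)-3-[3-(allyloxy)-4-methoxyphenyl]-2-(benzyloxy)-3-[3,5-bis(benzyloxy)phenoxy]prop-2-enoate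
Product: 11 (E)-3-[3-(allyloxy)-4-methoxyphenyl]-2-(benzyloxy)-3-[3,5-bis(benzyloxy)phenoxy]prop-2-enoic acid
Conditions: LiOH, THF/H2O, 50 °C; then 1 M HCl
Reagents that add atoms: lithium hydroxide, [Li+].[OH-]
Why: Saponification (acyl–oxygen cleavage by hydroxide) of the hindered ethyl ester in a methanol-free medium, so that no alkoxide can exchange the aryloxy group by conjugate addition–elimination.

Step 7
Reactants: 11 (E)-3-[3-(allyloxy)-4-methoxyphenyl]-2-(benzyloxy)-3-[3,5-bis(benzyloxy)phenoxy]prop-2-enoic acid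
Product: 13 2-[3-(allyloxy)-4-methoxyphenyl]-3,5,7-tris(benzyloxy)-4H-chromen-4-one, via mixed trifluoroacetic anhydride 12 (not isolated)
Conditions: (CF3CO)2O, CH2Cl2, 0 °C → rt
Reagents that add atoms: none
Why: (CF3CO)2O converts the acid into mixed anhydride 12, whose acyl carbon (reacting directly or after ionisation to the acylium ion) is attacked by the ring A carbon ortho to the vinyl ether oxygen, and loss of a proton from the Wheland intermediate gives the chromen-4-one. This is an intramolecular Friedel–Crafts acylation, closest to the known cyclisation of β-aryloxycinnamic acids to flavones. Ring C closes as a six-membered ring through the new C4–C4a bond in a 6-exo-trig attack on the anhydride carbonyl. No stereocenter is formed. The selectivity needed is ring A over ring B and over the phenyl of the C2 benzyl ether: the two ortho carbons of the 3,5-bis(benzyloxy)phenoxy ring are equivalent and triply oxygen-activated, whereas ring B would need the other alkene geometry and a five-membered (indenone) closure and the benzyl phenyl is unactivated. Reversible protonation at the acrylate α-carbon of the push–pull enol ether should interconvert the E and Z acids so that both feed the cyclisation, and the benzyl and allyl ethers tolerate the anhydride.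

Step 8
Reactants: 13 2-[3-(allyloxy)-4-methoxyphenyl]-3,5,7-tris(benzyloxy)-4H-chromen-4-one
Product: 14 3,5,7-tris(benzyloxy)-2-(3-hydroxy-4-methoxyphenyl)-4H-chromen-4-one
Conditions: Pd(PPh3)4 (cat.), morpholine, THF, rt
Reagents that add atoms: none
Why: Tsuji–Trost-type O-deallylation: zerovalent palladium ionises the aryl allyl ether to a π-allyl complex that morpholine captures, which frees the 3'-phenol while the benzyl ethers, inert to this catalyst, stay in place.

Step 9
Reactants: 14 3,5,7-tris(benzyloxy)-2-(3-hydroxy-4-methoxyphenyl)-4H-chromen-4-one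
Product: 15 2-methoxy-5-[3,5,7-tris(benzyloxy)-4-oxo-4H-chromen-2-yl]phenyl pivalate
Conditions: t-BuCOCl, Et3N, DMAP (cat.), CH2Cl2, 0 °C → rt
Reagents that add atoms: pivaloyl chloride, CC(C)(C)C(=O)Cl
Why: Acylation of the only free hydroxyl with an acid chloride under DMAP catalysis gives a hindered aryl ester that should outlast hydrogenolysis and sulfation yet fall to hydroxide at the end.

Step 10
Reactants: 15 2-methoxy-5-[3,5,7-tris(benzyloxy)-4-oxo-4H-chromen-2-yl]phenyl pivalate
Product: 16 2-methoxy-5-(3,5,7-trihydroxy-4-oxo-4H-chromen-2-yl)phenyl pivalate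
Conditions: H2 (1 atm), Pd/C, THF/MeOH, rt
Reagents that add atoms: none
Why: Catalytic hydrogenolysis of the three benzyl ethers (two aryl, one enol-type) over palladium; the aryl pivalate, the methyl ether and the conjugated chromone are not reduced at 1 atm and room temperature.

Step 11
Reactants: 16 2-methoxy-5-(3,5,7-trihydroxy-4-oxo-4H-chromen-2-yl)phenyl pivalate
Product: 18 5-hydroxy-2-(3-hydroxy-4-methoxyphenyl)-4-oxo-4H-chromene-3,7-diyl bis(hydrogen sulfate), via 3'-O-pivaloyl 3,7-bis(hydrogen sulfate) 17 (not isolated)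
Conditions: SO3·pyridine, pyridine, rt; then aq. NaOH, MeOH, rt; then sulfonic acid resin (H+ form), H2O, 0 °C
Reagents that add atoms: sulfur trioxide–pyridine complex, [O-]S(=O)(=O)[n+]1ccccc1
Why: O-Sulfation of phenols by the SO3–pyridine complex: the acidic 7-OH and the enolic 3-OH react, whereas the 5-OH is tied up in a six-membered hydrogen bond to the C4 carbonyl and is left alone; aryl sulfate monoanions resist hydroxide, so base then removes the pivalate (ester hydrolysis) without touching the sulfates.

Compound list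

1 | isovanillin (3-hydroxy-4-methoxybenzaldehyde) | COc1ccc(C=O)cc1O | starting material
2 | allyl bromide | C=CCBr | starting material
3 | 3-(allyloxy)-4-methoxybenzaldehyde | COc1ccc(C=O)cc1OCC=C | intermediate
4 | ethyl 2-(benzyloxy)acetate | CCOC(=O)COCc1ccccc1 | starting material
5 | lithium ester enolate of 4, lithium 2-(benzyloxy)-1-ethoxyethen-1-olate (drawn as the chelated isomer; its geometry has no bearing on the route) | CCO/C([O-])=C/OCc1ccccc1.[Li+] | intermediate (not isolated)
6 | ethyl 3-[3-(allyloxy)-4-methoxyphenyl]-2-(benzyloxy)-3-hydroxypropanoate, racemic, syn/anti mixture | CCOC(=O)C(OCc1ccccc1)C(O)c1ccc(OC)c(OCC=C)c1 | intermediate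
7 | ethyl 3-[3-(allyloxy)-4-methoxyphenyl]-2-(benzyloxy)-3-oxopropanoate, racemic | CCOC(=O)C(OCc1ccccc1)C(=O)c1ccc(OC)c(OCC=C)c1 | intermediate
8 | ethyl 3-[3-(allyloxy)-4-methoxyphenyl]-2-(benzyloxy)-3-chloroprop-2-enoate, E/Z mixture | CCOC(=O)C(OCc1ccccc1)=C(Cl)c1ccc(OC)c(OCC=C)c1 | intermediate
9 | 3,5-bis(benzyloxy)phenol | Oc1cc(OCc2ccccc2)cc(OCc2ccccc2)c1 | starting material
10 | ethyl (E)-3-[3-(allyloxy)-4-methoxyphenyl]-2-(benzyloxy)-3-[3,5-bis(benzyloxy)phenoxy]prop-2-enoate | CCOC(=O)/C(OCc1ccccc1)=C(/c1ccc(OC)c(OCC=C)c1)Oc1cc(OCc2ccccc2)cc(OCc2ccccc2)c1 | intermediate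
11 | (E)-3-[3-(allyloxy)-4-methoxyphenyl]-2-(benzyloxy)-3-[3,5-bis(benzyloxy)phenoxy]prop-2-enoic acid | O=C(O)/C(OCc1ccccc1)=C(/c1ccc(OC)c(OCC=C)c1)Oc1cc(OCc2ccccc2)cc(OCc2ccccc2)c1 | intermediate (precursor of the key step)
12 | mixed anhydride of 11 with trifluoroacetic acid, (E) | O=C(OC(=O)C(F)(F)F)/C(OCc1ccccc1)=C(/c1ccc(OC)c(OCC=C)c1)Oc1cc(OCc2ccccc2)cc(OCc2ccccc2)c1 | intermediate (not isolated)
13 | 2-[3-(allyloxy)-4-methoxyphenyl]-3,5,7-tris(benzyloxy)-4H-chromen-4-one | COc1ccc(-c2oc3cc(OCc4ccccc4)cc(OCc4ccccc4)c3c(=O)c2OCc2ccccc2)cc1OCC=C | intermediate (product of the key step)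
14 | 3,5,7-tris(benzyloxy)-2-(3-hydroxy-4-methoxyphenyl)-4H-chromen-4-one | COc1ccc(-c2oc3cc(OCc4ccccc4)cc(OCc4ccccc4)c3c(=O)c2OCc2ccccc2)cc1O | intermediate
15 | 2-methoxy-5-[3,5,7-tris(benzyloxy)-4-oxo-4H-chromen-2-yl]phenyl pivalate | COc1ccc(-c2oc3cc(OCc4ccccc4)cc(OCc4ccccc4)c3c(=O)c2OCc2ccccc2)cc1OC(=O)C(C)(C)C | intermediate
16 | 2-methoxy-5-(3,5,7-trihydroxy-4-oxo-4H-chromen-2-yl)phenyl pivalate | COc1ccc(-c2oc3cc(O)cc(O)c3c(=O)c2O)cc1OC(=O)C(C)(C)C | intermediate
17 | 5-hydroxy-2-[4-methoxy-3-(pivaloyloxy)phenyl]-4-oxo-4H-chromene-3,7-diyl bis(hydrogen sulfate) | COc1ccc(-c2oc3cc(OS(=O)(=O)O)cc(O)c3c(=O)c2OS(=O)(=O)O)cc1OC(=O)C(C)(C)C | intermediate (not isolated)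
18 | 5-hydroxy-2-(3-hydroxy-4-methoxyphenyl)-4-oxo-4H-chromene-3,7-diyl bis(hydrogen sulfate) | COc1ccc(-c2oc3cc(OS(=O)(=O)O)cc(O)c3c(=O)c2OS(=O)(=O)O)cc1O | target

Total step count: 11.
Longest linear sequence: 11 steps (1 to 18); 2, 4 and 9 are purchased and enter the single linear line.

Steps most likely to fail

1. Step 7 (ring closure). The acyl carbon of the mixed anhydride is a vinylogous carbonate and may be too weak an electrophile. Intermolecular trifluoroacetylation of ring A, or acid cleavage of the aryl vinyl ether, could then outrun cyclisation. The fallback sets out from 3 and comes back at 13, closing ring C through the O1–C2 bond instead. Aldehyde 3 would be condensed (KOH, EtOH, rt, Claisen–Schmidt) with purchased 1-[2,4-bis(benzyloxy)-6-hydroxyphenyl]ethan-1-one to give the chalcone (E)-3-[3-(allyloxy)-4-methoxyphenyl]-1-[2,4-bis(benzyloxy)-6-hydroxyphenyl]prop-2-en-1-one F1. Algar–Flynn–Oyamada oxidation (aq. H2O2, NaOH, MeOH/THF, 0 °C → rt) would give 2-[3-(allyloxy)-4-methoxyphenyl]-5,7-bis(benzyloxy)-3-hydroxy-4H-chromen-4-one F2. O-Benzylation of its 3-hydroxyl (BnBr, K2CO3, DMF, 60 °C) would return to 13.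

2. Step 5 (aryl vinyl ether formation). Addition of the phenoxide to a β-carbon that is hindered and deactivated by the α-benzyloxy and p-methoxyaryl donors may be too slow, so that attack at the ester or thermal decomposition takes over. The fallback sets out from 7 and comes back at 11, and also bypasses steps 4 and 6. Keto ester 7 would be dealkoxycarbonylated (LiCl, wet DMSO, 140 °C, Krapcho) to 1-[3-(allyloxy)-4-methoxyphenyl]-2-(benzyloxy)ethan-1-one F3. Vilsmeier–Haack–Arnold chloroformylation (POCl3, DMF, 0 → 60 °C) would give 3-[3-(allyloxy)-4-methoxyphenyl]-2-(benzyloxy)-3-chloroprop-2-enal F4, a much stronger acceptor. Phenol 9 (K2CO3, DMF, rt) would displace chloride to give (E)-3-[3-(allyloxy)-4-methoxyphenyl]-2-(benzyloxy)-3-[3,5-bis(benzyloxy)phenoxy]prop-2-enal F5. Chlorite oxidation (NaClO2, NaH2PO4, 2-methyl-2-butene, t-BuOH/H2O, rt) would deliver acid 11.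

3. Step 11 (sulfation and unmasking). Sulfation may stop after one hydroxyl or run on to O5, and sulfate may be lost during the base stage or the isolation of a polar mixture that is hard to separate. The fallback sets out from 16 and comes back at 17. Triol 16 would be treated with 2,2,2-trichloroethyl chlorosulfate (Et3N, DMAP, THF, 0 °C → rt) to give the neutral, chromatographable diester 5-hydroxy-2-[4-methoxy-3-(pivaloyloxy)phenyl]-4-oxo-4H-chromene-3,7-diyl bis(2,2,2-trichloroethyl) bis(sulfate) F6. Zn dust with HCO2NH4 in MeOH at rt would unmask both sulfates by reductive elimination to give 17, which the base stage of step 11 turns into 18.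

Further compounds

F1 | step 7 | (E)-3-[3-(allyloxy)-4-methoxyphenyl]-1-[2,4-bis(benzyloxy)-6-hydroxyphenyl]prop-2-en-1-one | O=C(/C=C/c1ccc(OC)c(OCC=C)c1)c1c(O)cc(OCc2ccccc2)cc1OCc1ccccc1
F2 | step 7 | 2-[3-(allyloxy)-4-methoxyphenyl]-5,7-bis(benzyloxy)-3-hydroxy-4H-chromen-4-one | COc1ccc(-c2oc3cc(OCc4ccccc4)cc(OCc4ccccc4)c3c(=O)c2O)cc1OCC=C
F3 | step 5 | 1-[3-(allyloxy)-4-methoxyphenyl]-2-(benzyloxy)ethan-1-one | O=C(COCc1ccccc1)c1ccc(OC)c(OCC=C)c1
F4 | step 5 | 3-[3-(allyloxy)-4-methoxyphenyl]-2-(benzyloxy)-3-chloroprop-2-enal, E/Z mixture | O=CC(OCc1ccccc1)=C(Cl)c1ccc(OC)c(OCC=C)c1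
F5 | step 5 | (E)-3-[3-(allyloxy)-4-methoxyphenyl]-2-(benzyloxy)-3-[3,5-bis(benzyloxy)phenoxy]prop-2-enal | O=C/C(OCc1ccccc1)=C(/c1ccc(OC)c(OCC=C)c1)Oc1cc(OCc2ccccc2)cc(OCc2ccccc2)c1
F6 | step 11 | 5-hydroxy-2-[4-methoxy-3-(pivaloyloxy)phenyl]-4-oxo-4H-chromene-3,7-diyl bis(2,2,2-trichloroethyl) bis(sulfate) | COc1ccc(-c2oc3cc(OS(=O)(=O)OCC(Cl)(Cl)Cl)cc(O)c3c(=O)c2OS(=O)(=O)OCC(Cl)(Cl)Cl)cc1OC(=O)C(C)(C)C
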